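Ring B is disconnected at C1'–C2' and C5'–C6'. The 2-ethynyl group of a fully acylated 3,5,7-trioxygenated 8-methoxychromone and the Danishefsky diene combine in a (4+2) cycloaddition, and loss of methanol then gives the para-disubstituted benzene ring and, in the same operation, O4' as the only free hydroxyl, para to C1'. That para relationship in ring B, and the need to prenylate O4' alone among four oxygens, is the feature exploited. The precursor is 2-ethynyl-8-methoxychromen-4-one carrying pivalate esters at O3, O5 and O7; the esters make the alkyne more electron-poor and later leave under base, so no acid meets the prenyl ether.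

Key step: step 11

Remark: tributyl[(methoxymethoxy)methyl]stannane and the zinc amide TMP2Zn·2MgCl2·2LiCl (TMP = 2,2,6,6-tetramethylpiperidide, titrated THF solution) are taken as purchased or pre-made reagents; locants follow flavone numbering (ring A C5–C8, ring B primed).

Step 1
Reactants: 1 2,4,6-trihydroxybenzaldehyde
Product: 2 2-hydroxy-4,6-bis(methoxymethoxy)benzaldehyde
Conditions: MOMCl (2.2 equiv), iPr2NEt (3 equiv), CH2Cl2, 0 °C to rt
Reagents that add atoms: chloromethyl methyl ether, COCCl
Why: Williamson-type O-alkylation with the chloromethyl ether should stop at the bis-ether because the last ortho hydroxyl is locked in a hydrogen bond to the formyl oxygen and is the least nucleophilic, which leaves free exactly the phenol that later becomes O1.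

Step 2
Reactants: 2 2-hydroxy-4,6-bis(methoxymethoxy)benzaldehyde
Product: 3 2-hydroxy-3-iodo-4,6-bis(methoxymethoxy)benzaldehyde
Conditions: NIS (1.05 equiv), DMF, 0 °C, dark
Reagents that add atoms: N-iodosuccinimide, O=C1CCC(=O)N1I
Why: Electrophilic aromatic iodination is expected ortho to the chelated phenol (C3), the usual site for 2-hydroxy-4,6-dialkoxyaryl carbonyl compounds, since C5 is flanked by two acetal ethers, and one equivalent of reagent guards against di-iodination.

Step 3
Reactants: 3 2-hydroxy-3-iodo-4,6-bis(methoxymethoxy)benzaldehyde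
Product: 4 2-hydroxy-3-methoxy-4,6-bis(methoxymethoxy)benzaldehyde
Conditions: NaOMe (6 equiv), CuI (0.3 equiv), MeOH–DMF, 100 °C
Reagents that add atoms: sodium methoxide, C[O-].[Na+]
Why: Copper-catalysed Ullmann-type C–O coupling of an ortho-iodophenoxide with methoxide (the reaction type that converts 5-iodovanillin into syringaldehyde) should replace iodine by the methoxy group that becomes C8–OMe, the phenoxide shielding the formyl group from methoxide and the acetal ethers being inert to base.

Step 4
Reactants: 4 2-hydroxy-3-methoxy-4,6-bis(methoxymethoxy)benzaldehyde; 5 tributyl[(methoxymethoxy)methyl]stannane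
Product: 7 2-[1-hydroxy-2-(methoxymethoxy)ethyl]-6-methoxy-3,5-bis(methoxymethoxy)phenol (racemic), via (methoxymethoxy)methyllithium 6 (not isolated)
Conditions: 5 (2.4 equiv), n-BuLi (2.3 equiv), THF, −78 °C; then 4, −78 to −40 °C; AcOH quench
Reagents that add atoms: none
Why: Tin–lithium exchange gives the α-alkoxymethyllithium, one equivalent of which deprotonates the phenol while the next adds to the aldehyde (1,2-addition of an organolithium), the carbinol centre forming as a racemate that the following oxidation removes.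

Step 5
Reactants: 7 2-[1-hydroxy-2-(methoxymethoxy)ethyl]-6-methoxy-3,5-bis(methoxymethoxy)phenol
Product: 8 1-[2-hydroxy-3-methoxy-4,6-bis(methoxymethoxy)phenyl]-2-(methoxymethoxy)ethan-1-one
Conditions: MnO2 (activated, 15 equiv), CH2Cl2, rt
Reagents that add atoms: none
Why: Oxidation of an electron-rich benzylic alcohol with MnO2, routine for ortho-hydroxybenzylic carbinols, should give the aryl ketone without touching the phenol, which ends hydrogen-bonded to the new carbonyl.

Step 6
Reactants: 8 1-[2-hydroxy-3-methoxy-4,6-bis(methoxymethoxy)phenyl]-2-(methoxymethoxy)ethan-1-one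
Product: 11 3,5,7-trihydroxy-8-methoxy-4H-chromen-4-one, via enaminone 9 (not isolated), via tris(methoxymethyl) chromone 10 (not isolated)
Conditions: DMF-DMA (3 equiv), toluene, 100 °C; AcOH (3 equiv), 60 °C until ring closure is complete; then HCl (2 M in MeOH), 40 °C
Reagents that add atoms: N,N-dimethylformamide dimethyl acetal, COC(OC)N(C)C
Why: Enaminone chromone synthesis: the activated methylene condenses with the amide acetal, the single free phenol adds to the aminomethylene carbon and dimethylamine is lost (6-endo-trig addition–elimination), so that, this phenol being the neighbour of the methoxy-bearing carbon, the methoxy group can only end at C8; methanolic HCl then exchanges the three acetal ethers for hydroxyls by transacetalisation after the ring is closed.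

Step 7
Reactants: 11 3,5,7-trihydroxy-8-methoxy-4H-chromen-4-one
Product: 12 8-methoxy-4-oxo-4H-chromene-3,5,7-triyl tris(2,2-dimethylpropanoate)
Conditions: PivCl (5 equiv), pyridine, DMAP (0.2 equiv), 50 °C
Reagents that add atoms: pivaloyl chloride, CC(C)(C)C(=O)Cl
Why: DMAP-catalysed esterification acylates all three hydroxyls, the hydrogen-bonded O5–H under forcing, and the pivalates are chosen because they have no α-hydrogen, withstand the zinc amide, fluoride and carbonate of the coming steps, pull electron density out of the pyranone and leave at the end under methoxide.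

Step 8
Reactants: 12 8-methoxy-4-oxo-4H-chromene-3,5,7-triyl tris(2,2-dimethylpropanoate)
Product: 14 2-iodo-8-methoxy-4-oxo-4H-chromene-3,5,7-triyl tris(2,2-dimethylpropanoate), via diorganozinc 13 (not isolated)
Conditions: TMP2Zn·2MgCl2·2LiCl (0.6 equiv), THF, −20 °C to rt; then I2 (1.3 equiv), 0 °C
Reagents that add atoms: iodine, II
Why: Deprotonative zincation of chromones at C2 by hindered zinc amides is established, C3 is blocked and C2–H is acidified by O1, and the resulting arylzinc is too weak a nucleophile to attack or shift the neighbouring pivalate, so iodinolysis of the C–Zn bond should deliver the 2-iodide.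

Step 9
Reactants: 14 2-iodo-8-methoxy-4-oxo-4H-chromene-3,5,7-triyl tris(2,2-dimethylpropanoate); 15 trimethylsilylacetylene
Product: 16 8-methoxy-4-oxo-2-[(trimethylsilyl)ethynyl]-4H-chromene-3,5,7-triyl tris(2,2-dimethylpropanoate)
Conditions: Pd(PPh3)2Cl2 (3 mol%), CuI (5 mol%), Et3N (3 equiv), THF, rt
Reagents that add atoms: none
Why: Sonogashira coupling, in which the C2–I bond, a vinylogous acyl iodide, adds readily to zerovalent palladium and the tertiary amine base cannot substitute at C2.

Step 10
Reactants: 16 8-methoxy-4-oxo-2-[(trimethylsilyl)ethynyl]-4H-chromene-3,5,7-triyl tris(2,2-dimethylpropanoate)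
Product: 17 2-ethynyl-8-methoxy-4-oxo-4H-chromene-3,5,7-triyl tris(2,2-dimethylpropanoate)
Conditions: TBAF (1.1 equiv), AcOH (1.3 equiv), THF, −20 to 0 °C
Reagents that add atoms: none
Why: Fluoride-induced protodesilylation of the alkynylsilane, buffered with acetic acid so that neither the esters nor the electron-poor alkyne meet a basic nucleophile.

Step 11
Reactants: 17 2-ethynyl-8-methoxy-4-oxo-4H-chromene-3,5,7-triyl tris(2,2-dimethylpropanoate); 18 (E)-1-methoxy-3-(trimethylsilyloxy)buta-1,3-diene
Product: 21 2-(4-hydroxyphenyl)-8-methoxy-4-oxo-4H-chromene-3,5,7-triyl tris(2,2-dimethylpropanoate), via cyclohexadiene adduct 19 (not isolated), via aryl silyl ether 20 (not isolated)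
Conditions: 18 (4 equiv), toluene (0.5 M), 110 °C, sealed tube; then 1 M HCl (aq), THF, rt
Reagents that add atoms: none
Why: Proposed new method: the ethynyl group is conjugated through C2=C3 with the C4 carbonyl and, with acyloxy instead of alkoxy groups at O3, O5 and O7, is an electron-poor, ynone-like 2π partner whose terminal carbon is the acceptor end, so the diene should add in a concerted but asynchronous normal-demand (4+2) cycloaddition in which its CH2 terminus bonds to the alkyne terminus and its methoxy-bearing carbon bonds to the carbon that becomes C1'. The closest known reaction type is the cycloaddition of 1-methoxy-3-silyloxybutadienes with acetylenic ketones and propiolates, which gives para-acylphenols after loss of methanol; an ethynyl group on a chromone has not been used in this role. Ring B is closed by the intermolecular cycloaddition itself (two σ-bonds in one step) and aromatised when cyclohexa-1,4-diene 19 undergoes 1,4-elimination of methanol to aryl silyl ether 20, which dilute acid hydrolyses to phenol 21. The methoxy-bearing carbon of 19 is a transient racemic stereocentre that vanishes on aromatisation, so nothing has to be controlled there. The step needs regioselectivity (oxygen para and not meta to C1') and chemoselectivity (the alkyne, not the C2=C3 bond or the carbonyl): the first comes from the polarisation of the two partners, nucleophilic diene terminus to electrophilic alkyne terminus, the second from the absence of Lewis acid and the full substitution of C2=C3. Excess diene, high concentration and heat are meant to compensate for the residual donation from O1 and O3.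

Step 12
Reactants: 21 2-(4-hydroxyphenyl)-8-methoxy-4-oxo-4H-chromene-3,5,7-triyl tris(2,2-dimethylpropanoate); 22 1-bromo-3-methylbut-2-ene (prenyl bromide)
Product: 23 8-methoxy-2-{4-[(3-methylbut-2-en-1-yl)oxy]phenyl}-4-oxo-4H-chromene-3,5,7-triyl tris(2,2-dimethylpropanoate)
Conditions: K2CO3 (1.5 equiv), acetone, 45 °C
Reagents that add atoms: none
Why: Williamson etherification (SN2 at the primary allylic bromide) of the only free phenol, with the hindered pivalates resisting acyl transfer to the phenoxide under carbonate in acetone.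

Step 13
Reactants: 23 8-methoxy-2-{4-[(3-methylbut-2-en-1-yl)oxy]phenyl}-4-oxo-4H-chromene-3,5,7-triyl tris(2,2-dimethylpropanoate)
Product: 24 3,5,7-trihydroxy-8-methoxy-2-{4-[(3-methylbut-2-en-1-yl)oxy]phenyl}-4H-chromen-4-one (3,5,7-trihydroxy-8-methoxy-4'-prenyloxyflavone)
Conditions: NaOMe (4 equiv), MeOH–THF, 0 °C to rt, argon; then AcOH
Reagents that add atoms: none
Why: Methoxide transesterification (Zemplén-type methanolysis) should release O3–H, O5–H and O7–H as methyl pivalate departs, while the allylic aryl ether, the 8-methoxy group and the 2-arylpyranone are inert to methoxide at room temperature; no stereocentre is involved.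

Compound list
1 | 2,4,6-trihydroxybenzaldehyde | O=Cc1c(O)cc(O)cc1O | starting material
2 | 2-hydroxy-4,6-bis(methoxymethoxy)benzaldehyde | O=Cc1c(O)cc(OCOC)cc1OCOC | intermediate
3 | 2-hydroxy-3-iodo-4,6-bis(methoxymethoxy)benzaldehyde | O=Cc1c(O)c(I)c(OCOC)cc1OCOC | intermediate
4 | 2-hydroxy-3-methoxy-4,6-bis(methoxymethoxy)benzaldehyde | O=Cc1c(O)c(OC)c(OCOC)cc1OCOC | intermediate
5 | tributyl[(methoxymethoxy)methyl]stannane | CCCC[Sn](CCCC)(CCCC)COCOC | starting material
6 | (methoxymethoxy)methyllithium | [Li]COCOC | intermediate (not isolated)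
7 | 2-[1-hydroxy-2-(methoxymethoxy)ethyl]-6-methoxy-3,5-bis(methoxymethoxy)phenol, racemic | COCOCC(O)c1c(O)c(OC)c(OCOC)cc1OCOC | intermediate
8 | 1-[2-hydroxy-3-methoxy-4,6-bis(methoxymethoxy)phenyl]-2-(methoxymethoxy)ethan-1-one | COCOCC(=O)c1c(O)c(OC)c(OCOC)cc1OCOC | intermediate
9 | 3-(dimethylamino)-1-[2-hydroxy-3-methoxy-4,6-bis(methoxymethoxy)phenyl]-2-(methoxymethoxy)prop-2-en-1-one, double-bond geometry not defined (both isomers close) | COCOC(=CN(C)C)C(=O)c1c(O)c(OC)c(OCOC)cc1OCOC | intermediate (not isolated)
10 | 8-methoxy-3,5,7-tris(methoxymethoxy)-4H-chromen-4-one | COCOc1cc(OCOC)c2c(=O)c(OCOC)coc2c1OC | intermediate (not isolated)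
11 | 3,5,7-trihydroxy-8-methoxy-4H-chromen-4-one | COc1c(O)cc(O)c2c(=O)c(O)coc12 | intermediate
12 | 8-methoxy-4-oxo-4H-chromene-3,5,7-triyl tris(2,2-dimethylpropanoate) | COc1c(OC(=O)C(C)(C)C)cc(OC(=O)C(C)(C)C)c2c(=O)c(OC(=O)C(C)(C)C)coc12 | intermediate
13 | bis{8-methoxy-4-oxo-3,5,7-tris[(2,2-dimethylpropanoyl)oxy]-4H-chromen-2-yl}zinc | COc1c(OC(=O)C(C)(C)C)cc(OC(=O)C(C)(C)C)c2c(=O)c(OC(=O)C(C)(C)C)c([Zn]c3oc4c(OC)c(OC(=O)C(C)(C)C)cc(OC(=O)C(C)(C)C)c4c(=O)c3OC(=O)C(C)(C)C)oc12 | intermediate (not isolated)
14 | 2-iodo-8-methoxy-4-oxo-4H-chromene-3,5,7-triyl tris(2,2-dimethylpropanoate) | COc1c(OC(=O)C(C)(C)C)cc(OC(=O)C(C)(C)C)c2c(=O)c(OC(=O)C(C)(C)C)c(I)oc12 | intermediate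
15 | trimethylsilylacetylene | C#C[Si](C)(C)C | starting material
16 | 8-methoxy-4-oxo-2-[(trimethylsilyl)ethynyl]-4H-chromene-3,5,7-triyl tris(2,2-dimethylpropanoate) | COc1c(OC(=O)C(C)(C)C)cc(OC(=O)C(C)(C)C)c2c(=O)c(OC(=O)C(C)(C)C)c(C#C[Si](C)(C)C)oc12 | intermediate
17 | 2-ethynyl-8-methoxy-4-oxo-4H-chromene-3,5,7-triyl tris(2,2-dimethylpropanoate) | COc1c(OC(=O)C(C)(C)C)cc(OC(=O)C(C)(C)C)c2c(=O)c(OC(=O)C(C)(C)C)c(C#C)oc12 | intermediate (precursor of the key step)
18 | (E)-1-methoxy-3-(trimethylsilyloxy)buta-1,3-diene (Danishefsky diene) | CO/C=C/C(=C)O[Si](C)(C)C | starting material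
19 | 8-methoxy-2-[6-methoxy-4-(trimethylsilyloxy)cyclohexa-1,4-dien-1-yl]-4-oxo-4H-chromene-3,5,7-triyl tris(2,2-dimethylpropanoate), racemic | COc1c(OC(=O)C(C)(C)C)cc(OC(=O)C(C)(C)C)c2c(=O)c(OC(=O)C(C)(C)C)c(C3=CCC(O[Si](C)(C)C)=CC3OC)oc12 | intermediate (not isolated)
20 | 8-methoxy-4-oxo-2-[4-(trimethylsilyloxy)phenyl]-4H-chromene-3,5,7-triyl tris(2,2-dimethylpropanoate) | COc1c(OC(=O)C(C)(C)C)cc(OC(=O)C(C)(C)C)c2c(=O)c(OC(=O)C(C)(C)C)c(-c3ccc(O[Si](C)(C)C)cc3)oc12 | intermediate (not isolated)
21 | 2-(4-hydroxyphenyl)-8-methoxy-4-oxo-4H-chromene-3,5,7-triyl tris(2,2-dimethylpropanoate) | COc1c(OC(=O)C(C)(C)C)cc(OC(=O)C(C)(C)C)c2c(=O)c(OC(=O)C(C)(C)C)c(-c3ccc(O)cc3)oc12 | intermediate (product of the key step)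
22 | 1-bromo-3-methylbut-2-ene (prenyl bromide) | CC(C)=CCBr | starting material
23 | 8-methoxy-2-{4-[(3-methylbut-2-en-1-yl)oxy]phenyl}-4-oxo-4H-chromene-3,5,7-triyl tris(2,2-dimethylpropanoate) | COc1c(OC(=O)C(C)(C)C)cc(OC(=O)C(C)(C)C)c2c(=O)c(OC(=O)C(C)(C)C)c(-c3ccc(OCC=C(C)C)cc3)oc12 | intermediate
24 | 3,5,7-trihydroxy-8-methoxy-2-{4-[(3-methylbut-2-en-1-yl)oxy]phenyl}-4H-chromen-4-one | COc1c(O)cc(O)c2c(=O)c(O)c(-c3ccc(OCC=C(C)C)cc3)oc12 | target

Total step count: 13. Longest linear sequence: 13 steps (1 to 24); 5, 15, 18 and 22 are purchased.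

Steps most likely to fail

1. Step 11 (the proposed new method). The cycloaddition may be slower than thermal decay or oligomerisation of the diene, or the diene may behave as a silyl enol ether nucleophile instead of closing the ring, so that ring B is never formed. The fallback uses known chemistry and sets out from 12: the zincation of step 8 is repeated to diorganozinc 13, which is coupled in a Negishi reaction (Pd(PPh3)4, THF, 50 °C) with tert-butyl(4-iodophenoxy)dimethylsilane to 2-{4-[(tert-butyldimethylsilyl)oxy]phenyl}-8-methoxy-4-oxo-4H-chromene-3,5,7-triyl tris(2,2-dimethylpropanoate) F1. HF·pyridine in THF then frees O4' and the route is rejoined at 21.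

2. Step 3. Reductive loss of iodine or stalling of the C–O coupling at the doubly flanked carbon may prevail; placement of iodine at C5 in step 2 would have the same consequence. The fallback sets out from 2, needs neither step 2 nor step 3, and fixes the methoxy position through a uniquely free phenol.
   - Benzylation (BnBr, K2CO3, DMF) gives 2-(benzyloxy)-4,6-bis(methoxymethoxy)benzaldehyde F2.
   - Baeyer–Villiger oxidation (mCPBA, NaHCO3, CH2Cl2) gives 2-(benzyloxy)-4,6-bis(methoxymethoxy)phenyl formate F3, which K2CO3 in MeOH cleaves to 2-(benzyloxy)-4,6-bis(methoxymethoxy)phenol F4.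
   - Methylation (MeI, K2CO3, DMF) gives 1-(benzyloxy)-2-methoxy-3,5-bis(methoxymethoxy)benzene F5.
   - Hydrogenolysis (H2, 10% Pd/C, EtOAc) gives 2-methoxy-3,5-bis(methoxymethoxy)phenol F6.
   - Magnesium-mediated ortho-formylation (MgCl2, Et3N, paraformaldehyde, THF, reflux) can occur only at the single free ortho position and rejoins the route at 4.

3. Step 8. Metalation may be incomplete, or the amide or the arylzinc may attack an ester carbonyl or open the pyranone at C2. The fallback sets out from 12 and avoids deprotonation. TMSOTf (CH2Cl2, 0 °C) converts the pyranone into 8-methoxy-3,5,7-tris[(2,2-dimethylpropanoyl)oxy]-4-[(trimethylsilyl)oxy]chromenylium trifluoromethanesulfonate F7. The copper acetylide formed from 15 with CuI and iPr2NEt adds at C2 to give 8-methoxy-4-[(trimethylsilyl)oxy]-2-[(trimethylsilyl)ethynyl]-2H-chromene-3,5,7-triyl tris(2,2-dimethylpropanoate) F8 (racemic). Dehydrogenation of this silyl enol ether with DDQ restores the chromone and rejoins the route at 16.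

Further compounds
F1 | step 11 | 2-{4-[(tert-butyldimethylsilyl)oxy]phenyl}-8-methoxy-4-oxo-4H-chromene-3,5,7-triyl tris(2,2-dimethylpropanoate) | COc1c(OC(=O)C(C)(C)C)cc(OC(=O)C(C)(C)C)c2c(=O)c(OC(=O)C(C)(C)C)c(-c3ccc(O[Si](C)(C)C(C)(C)C)cc3)oc12
F2 | step 3 | 2-(benzyloxy)-4,6-bis(methoxymethoxy)benzaldehyde | O=Cc1c(OCc2ccccc2)cc(OCOC)cc1OCOC
F3 | step 3 | 2-(benzyloxy)-4,6-bis(methoxymethoxy)phenyl formate | O=COc1c(OCc2ccccc2)cc(OCOC)cc1OCOC
F4 | step 3 | 2-(benzyloxy)-4,6-bis(methoxymethoxy)phenol | Oc1c(OCc2ccccc2)cc(OCOC)cc1OCOC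
F5 | step 3 | 1-(benzyloxy)-2-methoxy-3,5-bis(methoxymethoxy)benzene | COc1c(OCc2ccccc2)cc(OCOC)cc1OCOC
F6 | step 3 | 2-methoxy-3,5-bis(methoxymethoxy)phenol | COc1c(O)cc(OCOC)cc1OCOC
F7 | step 8 | 8-methoxy-3,5,7-tris[(2,2-dimethylpropanoyl)oxy]-4-[(trimethylsilyl)oxy]chromenylium trifluoromethanesulfonate | COc1c(OC(=O)C(C)(C)C)cc(OC(=O)C(C)(C)C)c2c(O[Si](C)(C)C)c(OC(=O)C(C)(C)C)c[o+]c12.[O-]S(=O)(=O)C(F)(F)F
F8 | step 8 | 8-methoxy-4-[(trimethylsilyl)oxy]-2-[(trimethylsilyl)ethynyl]-2H-chromene-3,5,7-triyl tris(2,2-dimethylpropanoate), racemic | COc1c(OC(=O)C(C)(C)C)cc(OC(=O)C(C)(C)C)c2C(O[Si](C)(C)C)=C(OC(=O)C(C)(C)C)C(C#C[Si](C)(C)C)Oc12
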